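The route rests on cutting the bond between vinylic carbon C9 and acetoxy-bearing carbon C10 (side chain numbered from benzylic C1 on the resorcinol ring). The key step exploits the Z-allylic acetate unit C8=C9–C10(OAc): a 1-chloroalkyne, hexanal and acetic anhydride are merged in one flask. Hydroboration, a hydride-triggered 1,2-shift and boron-to-zinc exchange convert the linear chloroalkyne into a Z-alkenylzinc. A chiral amino-alcohol zinc catalyst adds it to one face of hexanal, and the zinc alkoxide is then acetylated. The C9–C10 bond, the Z geometry, the R centre and the ester thus arise together. The precursor is the bis-TIPS ether of 5-(9-chloronon-8-ynyl)resorcinol.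

Key step: step 5

Remark: the stereocentre C10 of the target is R, and (−)-MIB is assumed to keep its usual Si-face preference with the unbranched aldehyde hexanal.

Step 1
Reactants: 1 5-bromoresorcinol
Product: 2 1-bromo-3,5-bis(triisopropylsilyloxy)benzene
Conditions: TIPSCl (2.4 equiv), imidazole (5 equiv), DMF, rt
Reagents that add atoms: triisopropylsilyl chloride, CC(C)[Si](Cl)(C(C)C)C(C)C
Why: Imidazole-mediated O-silylation of both phenols should be clean, and the bulky TIPS ethers are chosen because they should survive aqueous phosphate, acetylide and organolithium reagents yet fall to buffered fluoride without harm to an acetate.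

Step 2
Reactants: 2 1-bromo-3,5-bis(triisopropylsilyloxy)benzene; 3 7-bromohept-1-ene
Product: 5 1-(7-bromoheptyl)-3,5-bis(triisopropylsilyloxy)benzene, via B-(7-bromoheptyl)-9-BBN 4 (not isolated)
Conditions: 3, 9-BBN, THF, 0 °C to rt; then 2, Pd(dppf)Cl2·CH2Cl2 (5 mol %), K3PO4 (3 M aq), THF/DMF, 50 °C
Reagents that add atoms: none
Why: Anti-Markovnikov hydroboration of the terminal alkene followed by B-alkyl Suzuki–Miyaura coupling should join C1 to the ring, because zerovalent palladium bearing dppf inserts into the aryl C–Br bond much faster than into the unactivated primary C–Br bond, which is kept for step 3.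

Step 3
Reactants: 5 1-(7-bromoheptyl)-3,5-bis(triisopropylsilyloxy)benzene
Product: 6 1-(non-8-yn-1-yl)-3,5-bis(triisopropylsilyloxy)benzene
Conditions: LiC≡CH·H2NCH2CH2NH2 (2 equiv), DMSO/THF, 0 °C to rt
Reagents that add atoms: lithium acetylide–ethylenediamine complex, [Li]C#C.NCCN
Why: SN2 alkylation of lithium acetylide by the unhindered primary bromide in a dipolar aprotic medium should install C8 and C9 as a terminal alkyne, the hindered aryl TIPS ethers being expected to withstand the short exposure.

Step 4
Reactants: 6 1-(non-8-yn-1-yl)-3,5-bis(triisopropylsilyloxy)benzene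
Product: 8 1-(9-chloronon-8-yn-1-yl)-3,5-bis(triisopropylsilyloxy)benzene, via lithium acetylide 7 (not isolated)
Conditions: n-BuLi (1.05 equiv), THF, −78 °C; NCS (1.2 equiv), −78 °C to rt
Reagents that add atoms: N-chlorosuccinimide, O=C1CCC(=O)N1Cl
Why: Deprotonation of the terminal alkyne and electrophilic chlorination of the lithium acetylide with NCS should give the 1-chloroalkyne, the acetylide being far more nucleophilic than the sterically shielded arene so that no ring chlorination is expected.

Step 5
Reactants: 8 1-(9-chloronon-8-yn-1-yl)-3,5-bis(triisopropylsilyloxy)benzene; 9 hexanal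
Product: 14 (10R,8Z)-1-[3,5-bis(triisopropylsilyloxy)phenyl]pentadec-8-en-10-yl acetate, via chloroalkenylborane 10 (not isolated), via Z-alkenylborane 11 (not isolated), via Z-alkenyl(ethyl)zinc 12 (not isolated), via ethylzinc alkoxide 13 (not isolated)
Conditions: Cy2BH (1.0 equiv), MTBE, 0 °C to rt; t-BuLi (1.05 equiv), −78 °C to rt; Et2Zn (1.2 equiv), −78 °C; TEEDA (N,N,N',N'-tetraethylethylenediamine, 30 mol %), (−)-MIB [(2S)-3-exo-morpholinoisoborneol, 10 mol %], hexanes, then 9 (slow addition), 0 °C; Ac2O (3 equiv), DMAP (10 mol %), 0 °C to rt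
Reagents that add atoms: acetic anhydride, CC(=O)OC(C)=O
Why: Syn hydroboration of 8 puts boron on the chlorine-bearing carbon C9 (10), t-BuLi then serves as a hydride donor to boron, and the resulting borohydride expels chloride by a 1,2-hydride shift with inversion at the sp2 carbon, so that only the Z-alkenylborane 11 should form. Boron-to-zinc exchange with Et2Zn proceeds with retention to give 12, and the zinc aminoalkoxide made from (−)-MIB binds 12 and hexanal in the bimetallic six-membered transition state typical of amino-alcohol-catalysed organozinc additions, in which the C9–C10 bond is formed; Ac2O then acylates the ethylzinc alkoxide 13 in the same flask. The closest known reaction type is the one-pot catalytic asymmetric Z-vinylation of aldehydes starting from 1-halo-1-alkynes, combined with the routine acylative quench of a zinc alkoxide. No ring is closed. The only new stereocentre, C10, is set by the catalyst: (−)-MIB directs the alkenyl group to the Si face of the aldehyde, which corresponds to R because alkenyl outranks pentyl, and (+)-MIB is available should the sense prove opposite. The step needs regioselective hydroboration and a pure Z geometry (both secured by the chlorine atom of 8, which directs boron to C9 and then leaves with inversion), alkenyl rather than ethyl transfer (sp2 groups migrate faster from mixed zinc reagents) and suppression of the racemic LiCl-promoted background addition (TEEDA sequesters LiCl without poisoning the chiral zinc catalyst).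

Step 6
Reactants: 14 (10R,8Z)-1-[3,5-bis(triisopropylsilyloxy)phenyl]pentadec-8-en-10-yl acetate
Product: 15 (10R,8Z)-1-(3,5-dihydroxyphenyl)pentadec-8-en-10-yl acetate
Conditions: TBAF (2.5 equiv), AcOH (3 equiv), THF, 0 °C
Reagents that add atoms: none
Why: Fluoride-induced desilylation of the two aryl silyl ethers is driven by Si–F bond formation and the good phenoxide leaving group, and the AcOH buffer protonates the phenoxides at once so that the allylic acetate, the Z alkene and the C10 centre should stay untouched.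

Compound list
1 | 5-bromoresorcinol | Oc1cc(O)cc(Br)c1 | starting material
2 | 1-bromo-3,5-bis(triisopropylsilyloxy)benzene | Brc1cc(O[Si](C(C)C)(C(C)C)C(C)C)cc(O[Si](C(C)C)(C(C)C)C(C)C)c1 | intermediate
3 | 7-bromohept-1-ene | C=CCCCCCBr | starting material
4 | B-(7-bromoheptyl)-9-borabicyclo[3.3.1]nonane | BrCCCCCCCB1C2CCCC1CCC2 | intermediate
5 | 1-(7-bromoheptyl)-3,5-bis(triisopropylsilyloxy)benzene | BrCCCCCCCc1cc(O[Si](C(C)C)(C(C)C)C(C)C)cc(O[Si](C(C)C)(C(C)C)C(C)C)c1 | intermediate
6 | 1-(non-8-yn-1-yl)-3,5-bis(triisopropylsilyloxy)benzene | C#CCCCCCCCc1cc(O[Si](C(C)C)(C(C)C)C(C)C)cc(O[Si](C(C)C)(C(C)C)C(C)C)c1 | intermediate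
7 | lithium acetylide of 6 | [Li]C#CCCCCCCCc1cc(O[Si](C(C)C)(C(C)C)C(C)C)cc(O[Si](C(C)C)(C(C)C)C(C)C)c1 | intermediate
8 | 1-(9-chloronon-8-yn-1-yl)-3,5-bis(triisopropylsilyloxy)benzene | ClC#CCCCCCCCc1cc(O[Si](C(C)C)(C(C)C)C(C)C)cc(O[Si](C(C)C)(C(C)C)C(C)C)c1 | intermediate
9 | hexanal | CCCCCC=O | starting material
10 | (Z)-(1-chloroalk-1-enyl)dicyclohexylborane (Cl cis to the chain, B on C9) | Cl/C(B(C1CCCCC1)C1CCCCC1)=C\CCCCCCCc1cc(O[Si](C(C)C)(C(C)C)C(C)C)cc(O[Si](C(C)C)(C(C)C)C(C)C)c1 | intermediate
11 | (Z)-alk-1-enyldicyclohexylborane (B cis to the chain) | B(C1CCCCC1)(C1CCCCC1)/C=C\CCCCCCCc1cc(O[Si](C(C)C)(C(C)C)C(C)C)cc(O[Si](C(C)C)(C(C)C)C(C)C)c1 | intermediate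
12 | (Z)-alk-1-enyl(ethyl)zinc | CC[Zn]/C=C\CCCCCCCc1cc(O[Si](C(C)C)(C(C)C)C(C)C)cc(O[Si](C(C)C)(C(C)C)C(C)C)c1 | intermediate
13 | ethylzinc (10R,8Z)-alkoxide | CCCCC[C@H](/C=C\CCCCCCCc1cc(O[Si](C(C)C)(C(C)C)C(C)C)cc(O[Si](C(C)C)(C(C)C)C(C)C)c1)O[Zn]CC | intermediate
14 | (10R,8Z)-1-[3,5-bis(triisopropylsilyloxy)phenyl]pentadec-8-en-10-yl acetate | CCCCC[C@H](/C=C\CCCCCCCc1cc(O[Si](C(C)C)(C(C)C)C(C)C)cc(O[Si](C(C)C)(C(C)C)C(C)C)c1)OC(C)=O | intermediate
15 | (10R,8Z)-1-(3,5-dihydroxyphenyl)pentadec-8-en-10-yl acetate | CCCCC[C@H](/C=C\CCCCCCCc1cc(O)cc(O)c1)OC(C)=O | target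

Total step count: 6
Longest linear sequence: 6 (1 → 2 → 5 → 6 → 8 → 14 → 15)

Steps most likely to fail

Step 5. Facial selectivity may be poor, because the unhindered, enolisable aldehyde leaves room for the racemic salt-promoted background addition. The hydride migration may also be incomplete. The fallback sets the centre by reduction instead of addition.
- Setting out from 6, an acyl Sonogashira coupling with hexanoyl chloride (PdCl2(PPh3)2, CuI, Et3N, THF, rt) would forge the same C9–C10 bond and give the ynone 1-[3,5-bis(triisopropylsilyloxy)phenyl]pentadec-8-yn-10-one F1.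
- Noyori asymmetric transfer hydrogenation (RuCl[(R,R)-TsDPEN](p-cymene), i-PrOH, rt) should give the (R)-propargylic alcohol F2.
- Acetylation (Ac2O, pyridine, DMAP, CH2Cl2) should give the (R)-propargylic acetate F3.
- Semihydrogenation (H2, Pd/CaCO3 poisoned with Pb(OAc)2, quinoline, EtOAc/hexane) comes back to the route at 14.

Step 2. The phenolic silyl groups may be lost in the warm aqueous phosphate medium, and hydrolysis or elimination may compete at the primary bromide. The fallback is anhydrous and free of base.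
- Setting out from 2, magnesium insertion (Mg turnings, THF, or exchange with i-PrMgCl·LiCl) would give 3,5-bis(triisopropylsilyloxy)phenylmagnesium bromide F4.
- Copper-catalysed Grignard alkylation with an excess of 1,7-dibromoheptane (Li2CuCl4, 5 mol %, THF, 0 °C) comes back to the route at 5.

Step 3. The aryl ethers may be desilylated by the amine-complexed acetylide in DMSO, and E2 elimination of the bromide may compete. The fallback installs the alkyne before the arene is present.
- Setting out from 3, alkylation of lithium trimethylsilylacetylide (TMS-acetylene, n-BuLi, THF/DMPU, −78 °C to rt) would give trimethyl(non-8-en-1-yn-1-yl)silane F5.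
- Chemoselective hydroboration of its alkene with 9-BBN would give the B-alkyl-9-BBN F6.
- B-alkyl Suzuki–Miyaura coupling with 2 (Pd(dppf)Cl2·CH2Cl2, K3PO4 aq, THF/DMF) should give the silylated alkyne 1-[9-(trimethylsilyl)non-8-yn-1-yl]-3,5-bis(triisopropylsilyloxy)benzene F7.
- Silver-catalysed protodesilylation (AgNO3, 10 mol %, acetone/H2O), which spares silyl ethers, comes back to the route at 6.

Further compounds
F1 | step 5 | 1-[3,5-bis(triisopropylsilyloxy)phenyl]pentadec-8-yn-10-one | CCCCCC(=O)C#CCCCCCCCc1cc(O[Si](C(C)C)(C(C)C)C(C)C)cc(O[Si](C(C)C)(C(C)C)C(C)C)c1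
F2 | step 5 | (R)-1-[3,5-bis(triisopropylsilyloxy)phenyl]pentadec-8-yn-10-ol | CCCCC[C@H](C#CCCCCCCCc1cc(O[Si](C(C)C)(C(C)C)C(C)C)cc(O[Si](C(C)C)(C(C)C)C(C)C)c1)O
F3 | step 5 | (R)-1-[3,5-bis(triisopropylsilyloxy)phenyl]pentadec-8-yn-10-yl acetate | CCCCC[C@H](C#CCCCCCCCc1cc(O[Si](C(C)C)(C(C)C)C(C)C)cc(O[Si](C(C)C)(C(C)C)C(C)C)c1)OC(C)=O
F4 | step 2 | 3,5-bis(triisopropylsilyloxy)phenylmagnesium bromide | Br[Mg]c1cc(O[Si](C(C)C)(C(C)C)C(C)C)cc(O[Si](C(C)C)(C(C)C)C(C)C)c1
F5 | step 3 | trimethyl(non-8-en-1-yn-1-yl)silane | C=CCCCCCC#C[Si](C)(C)C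
F6 | step 3 | B-[9-(trimethylsilyl)non-8-yn-1-yl]-9-borabicyclo[3.3.1]nonane | C[Si](C)(C)C#CCCCCCCCB1C2CCCC1CCC2
F7 | step 3 | 1-[9-(trimethylsilyl)non-8-yn-1-yl]-3,5-bis(triisopropylsilyloxy)benzene | C[Si](C)(C)C#CCCCCCCCc1cc(O[Si](C(C)C)(C(C)C)C(C)C)cc(O[Si](C(C)C)(C(C)C)C(C)C)c1
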